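The 5-alkylidene-5,6-dihydropyran-2-one (ring O1'–C2'–C3'–C4'–C5'–C6') is cut at C5'–C4' and O1'–C2'. Because C7 sits cis to C4' and trans to C6' across C8=C5', the ring maps onto a (Z)-β-iodo-γ-hydroxy enone, whose geometry comes from anti hydroiodination of an ynone. One Stille coupling with methyl (Z)-3-(tributylstannyl)acrylate then forms C5'–C4' with retention and lets the C6' hydroxyl close the lactone. The precursor is the complete carvone-derived cyclohexane core (spiro glycidate, furoyl ketone, two quaternary carbons, silyl-protected carbinol) carrying that iodoenone.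

Key step: step 15

Remark (labels): ring carbons keep carvone numbering. C1 is the former carbonyl carbon (later the spiro epoxide carbon), C2 carries the original methyl, C5 the former isopropenyl carbon, C6 the newly quaternised carbon. Cα is the glycidate CH, C7 and C8 are the side-chain carbons, and primed atoms belong to the pyranone.

Remark (chemistry): the C5 carbinol is carried as its tert-butyldimethylsilyl ether, which is more robust than a triethylsilyl ether. This lets the two triethylsilyl ethers be removed in its presence and keeps it intact in the acetic acid of step 13. Carbinol centres that are oxidised later (furyl carbinol, C7 carbinol) and the transient diol carbon are formed as mixtures and left undefined in the SMILES.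

Step 1
Reactants: 1 (S)-carvone
Product: 3 (5S,6R)-2,6-dimethyl-5-(prop-1-en-2-yl)cyclohex-2-en-1-one (trans-6-methylcarvone), via lithium dienolate 2 (not isolated)
Conditions: LiN(iPr)2, THF, −78 °C; MeI, −78 to −20 °C
Reagents that add atoms: iodomethane, CI
Why: Kinetic α′-deprotonation gives the cross-conjugated enolate and enolate alkylation (SN2 on MeI) should occur mainly anti to the adjacent isopropenyl group, giving the trans (5S,6R) isomer, which is separated from any cis epimer.

Step 2
Reactants: 3 trans-6-methylcarvone; 4 3-furaldehyde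
Product: 6 (2S,5S,6R)-2-[furan-3-yl(hydroxy)methyl]-2,6-dimethyl-5-(prop-1-en-2-yl)cyclohexan-1-one as a mixture of carbinol epimers, via lithium enolate 5 (not isolated)
Conditions: LiBH(sBu)3, THF, −78 °C; 4, −78 °C; AcOH, −78 °C
Reagents that add atoms: none
Why: In this reductive aldol reaction, conjugate hydride addition forms the C1–C2 enolate regiospecifically and the aldehyde should add by axial attack on the half-chair whose C5 and C6 substituents are equatorial, so the new C2–C bond forms cis to isopropenyl (C2 S), while the carbinol centre is accepted as a mixture because step 10 oxidises it.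

Step 3
Reactants: 6 aldol
Product: 7 triethylsilyl ether of 6
Conditions: Et3SiOTf, 2,6-lutidine, CH2Cl2, −78 to 0 °C
Reagents that add atoms: triethylsilyl triflate, CC[Si](CC)(CC)OS(=O)(=O)C(F)(F)F
Why: Silyl triflate etherification of the hindered secondary alcohol masks the aldol hydroxyl, so that the base of step 4 cannot trigger retro-aldol cleavage, and creates no stereocentre.

Step 4
Reactants: 7 silyl-protected aldol
Product: 10 ketone with quaternary C6 bearing methyl and CH2OSiEt3, via lithium enolate 8 (not isolated), via lithium alkoxide 9 (not isolated)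
Conditions: LiN(iPr)2, THF, −78 to 0 °C; CH2O (gas, from cracked paraformaldehyde), −78 °C; Et3SiCl, −78 to 0 °C
Reagents that add atoms: formaldehyde, C=O; chlorotriethylsilane, CC[Si](Cl)(CC)CC
Why: C6 carries the only enolisable hydrogen, and the aldol addition of its tetrasubstituted lithium enolate to formaldehyde should take place anti to the neighbouring isopropenyl group (pushed pseudoaxial by allylic strain with the C6 methyl), which makes C6 quaternary with CH2O trans to isopropenyl (C6 S), while in-flask O-silylation stops loss of formaldehyde.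

Step 5
Reactants: 10 doubly α-quaternary ketone
Product: 12 spiro methyl glycidate bearing both triethylsilyl ethers, via potassium chlorohydrin alkoxide 11 (not isolated)
Conditions: ClCH2CO2Me (excess), KN(SiMe3)2 (slow addition), THF, −78 to 0 °C
Reagents that add atoms: methyl chloroacetate, COC(=O)CCl
Why: In this Darzens glycidic ester condensation on a ketone that cannot enolise, the chloroester enolate should add axially to the C1 face flanked only by the equatorial C2 methyl and C6 CH2OSiEt3 (the other face is blocked by the axial CH(OSiEt3)furyl and C6 methyl groups of the chair that keeps isopropenyl equatorial), which sets C1, and anti-periplanar displacement of chloride by the alkoxide should turn the ester toward the C2-methyl flank, away from the larger CH2OSiEt3 flank, which sets Cα.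

Step 6
Reactants: 12 glycidate with isopropenyl group
Product: 14 C5 methyl ketone, via diol 13 (not isolated)
Conditions: OsO4 (cat.), NaIO4, 2,6-lutidine, dioxane–H2O, rt
Reagents that add atoms: osmium tetroxide, O=[Os](=O)(=O)=O (delivers the oxygen); sodium periodate, [Na+].[O-]I(=O)(=O)=O (restores it and cleaves the diol)
Why: In this Lemieux–Johnson oxidation OsO4 dihydroxylates the electron-rich 1,1-disubstituted alkene faster than the furan and periodate cleaves diol 13 to the methyl ketone (ozone is avoided because it would cleave the furan), with lutidine buffering so that C5 does not epimerise.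

Step 7
Reactants: 14 methyl ketone
Product: 15 (R)-carbinol
Conditions: (S)-2-methyl-CBS-oxazaborolidine (cat.), BH3·SMe2, THF, −20 °C; MeOH
Reagents that add atoms: none
Why: In this Corey–Bakshi–Shibata reduction the (S)-oxazaborolidine–borane complex binds the ketone with the bulky ring carbon away from the catalyst and should deliver hydride to give the (R)-carbinol under reagent control, in the same sense in which acetophenone gives the (R)-alcohol, while ester, epoxide, silyl ethers and furan are untouched at −20 °C.

Step 8
Reactants: 15 carbinol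
Product: 16 tert-butyldimethylsilyl ether of 15
Conditions: tBuMe2SiOTf, 2,6-lutidine, CH2Cl2, −78 to 0 °C
Reagents that add atoms: tert-butyldimethylsilyl triflate, CC(C)(C)[Si](C)(C)OS(=O)(=O)C(F)(F)F
Why: Silyl triflate etherification puts on the carbinol a silyl group more robust than the two triethylsilyl ethers, so that these can be removed selectively in step 9 and the ether survives acetic acid in step 13.

Step 9
Reactants: 16 tris-silyl ether
Product: 17 diol (furyl carbinol and C7 primary alcohol free)
Conditions: HF·pyridine, pyridine, THF, 0 °C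
Reagents that add atoms: none
Why: Buffered HF·pyridine cleaves triethylsilyl ethers much faster than a secondary tert-butyldimethylsilyl ether (selective desilylation), and the diol is oxidised at once so that the furyl carbinol has no time to lactonise onto the ester.

Step 10
Reactants: 17 diol
Product: 18 furyl ketone C7 aldehyde
Conditions: Dess–Martin periodinane, NaHCO3, CH2Cl2, 0 °C to rt
Reagents that add atoms: none
Why: Dess–Martin oxidation converts the primary alcohol into the C7 aldehyde and the furyl carbinol into the ketone in one operation under buffered, non-epimerising conditions that furan and glycidate tolerate, and it erases the unselective carbinol centre of step 2.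

Step 11
Reactants: 18 keto aldehyde; 19 2-methylbut-3-yn-2-ol
Product: 21 propargylic alcohol as a mixture of C7 epimers, via dilithio alkynolate 20 (not isolated)
Conditions: 19, nBuLi (2 equiv per 19), THF, −78 to 0 °C; 18, −78 °C; NH4Cl (aq)
Reagents that add atoms: none
Why: In this acetylide addition the dilithio derivative of 19 should attack the non-enolisable aldehyde much faster than the furan-conjugated ketone shielded by quaternary C2 or the methyl ester at −78 °C, and the configuration at C7 does not matter because step 12 oxidises it.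

Step 12
Reactants: 21 propargylic alcohol
Product: 22 γ-hydroxy ynone
Conditions: Dess–Martin periodinane, NaHCO3, CH2Cl2, rt
Reagents that add atoms: none
Why: Dess–Martin oxidation of the secondary propargylic alcohol gives the ynone, while the tertiary alcohol cannot be oxidised.

Step 13
Reactants: 22 ynone
Product: 23 (Z)-β-iodo-γ-hydroxy enone (precursor of the key step)
Conditions: NaI, AcOH, MeCN, 0 °C to rt
Reagents that add atoms: sodium iodide, [Na+].[I-]
Why: In this hydroiodination of an ynone, iodide adds to C5' and the allenolate is protonated at C8 anti to iodine, so iodine ends cis to C7 (the kinetic (Z)-β-iodoenone), the tertiary hydroxyl lies trans to the ketone and cannot cyclise, and mild acid at or below room temperature should spare the sterically shielded glycidate and the silyl ether.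

Step 14
Reactants: 24 methyl propiolate
Product: 25 methyl (Z)-3-(tributylstannyl)acrylate
Conditions: Bu3SnH, Et3B (cat.), air, toluene, −78 to 0 °C; chromatography
Reagents that add atoms: tributyltin hydride, CCCC[SnH](CCCC)CCCC
Why: In this radical-chain hydrostannation the stannyl radical adds to the terminal alkyne carbon and the α-ester vinyl radical takes hydrogen anti to tin, so the (Z)-β-stannyl acrylate is the kinetic product at low temperature and is freed from minor E and α isomers by chromatography.

Step 15
Reactants: 23 (Z)-β-iodo-γ-hydroxy enone; 25 methyl (Z)-3-(tributylstannyl)acrylate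
Product: 27 tert-butyldimethylsilyl ether of the target, via hydroxy dienoate 26 (not isolated)
Conditions: Pd2(dba)3 (cat.), AsPh3, CuI (cat.), NMP, rt to 40 °C
Reagents that add atoms: none
Why: Zerovalent palladium inserts into the C5'–I bond of 23 with retention, CuI-assisted tin-to-palladium transfer brings in the (Z)-acrylate unit, and reductive elimination from divalent palladium forms C5'–C4' so that C7 stays cis to C4' and the ester stays cis on C3'=C4'. The closest known reaction type is the Stille coupling of (Z)-β-iodoenones and of (Z)-3-stannylacrylates, whose products lactonise onto a neighbouring hydroxyl. The pyranone ring closes by 6-exo-trig acyl substitution: the C6' hydroxyl of 26, held next to C2' by the cis C3'=C4' bond and helped by the gem-dimethyl group, attacks the ester and expels methanol. No stereocentre is formed; only the two alkene geometries matter, and both are inherited from the coupling partners because neither oxidative addition nor transmetallation scrambles a vinyl geometry under these mild, neutral conditions, which AsPh3 and CuI make possible near room temperature. Chemoselectivity rests on the vinyl iodide being the only site for oxidative addition, while the glycidate, the furan, the silyl ether and the two non-enolisable ketones are spectators. The hydroxyl cannot add to the C7 ketone because it sits trans to it across C8=C5'.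

Step 16
Reactants: 27 silyl ether of the target
Product: 28 target (CNP0293135.1)
Conditions: HF·pyridine, pyridine, THF, 0 °C to rt
Reagents that add atoms: none
Why: Fluoride-mediated desilylation with buffered HF·pyridine removes the last silyl ether without base, so the dienone-lactone, the glycidate and the furan should survive, and no stereocentre is touched.

Compound list

1 | (S)-carvone, (5S)-2-methyl-5-(prop-1-en-2-yl)cyclohex-2-en-1-one | CC1=CC[C@@H](CC1=O)C(C)=C | starting material
2 | lithium dienolate of 1 (O–Li on C1, C1=C6 and C2=C3, C5 S) | [Li+].[O-]C1=C[C@@H](C(C)=C)CC=C1C | intermediate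
3 | (5S,6R)-2,6-dimethyl-5-(prop-1-en-2-yl)cyclohex-2-en-1-one | CC1=CC[C@@H]([C@@H](C)C1=O)C(C)=C | intermediate
4 | 3-furaldehyde (furan-3-carbaldehyde) | O=Cc1ccoc1 | starting material
5 | lithium (5S,6R)-2,6-dimethyl-5-(prop-1-en-2-yl)cyclohex-1-en-1-olate | [Li+].[O-]C1=C(C)CC[C@H](C(C)=C)[C@H]1C | intermediate
6 | (2S,5S,6R)-2-[furan-3-yl(hydroxy)methyl]-2,6-dimethyl-5-(prop-1-en-2-yl)cyclohexan-1-one, carbinol carbon as a mixture | O=C1[C@](C)(C(O)c2ccoc2)CC[C@H](C(C)=C)[C@H]1C | intermediate
7 | (2S,5S,6R)-2-[furan-3-yl(triethylsilyloxy)methyl]-2,6-dimethyl-5-(prop-1-en-2-yl)cyclohexan-1-one | O=C1[C@](C)(C(O[Si](CC)(CC)CC)c2ccoc2)CC[C@H](C(C)=C)[C@H]1C | intermediate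
8 | lithium enolate of 7 (O–Li on C1, C1=C6; C2 S, C5 R) | [Li+].[O-]C1=C(C)[C@@H](C(C)=C)CC[C@@]1(C)C(O[Si](CC)(CC)CC)c1ccoc1 | intermediate
9 | lithium alkoxide of the C6-hydroxymethyl ketone (C2 S, C5 R, C6 S) | O=C1[C@](C)(C(O[Si](CC)(CC)CC)c2ccoc2)CC[C@H](C(C)=C)[C@@]1(C)C[O-].[Li+] | intermediate
10 | (2S,5R,6S)-2-[furan-3-yl(triethylsilyloxy)methyl]-2,6-dimethyl-5-(prop-1-en-2-yl)-6-[(triethylsilyloxy)methyl]cyclohexan-1-one | O=C1[C@](C)(C(O[Si](CC)(CC)CC)c2ccoc2)CC[C@H](C(C)=C)[C@@]1(C)CO[Si](CC)(CC)CC | intermediate
11 | potassium alkoxide of the chlorohydrin from 10 and methyl chloroacetate (Cα R, C1 S, C2 S, C5 R, C6 S) | [K+].COC(=O)[C@H](Cl)[C@@]1([O-])[C@](C)(C(O[Si](CC)(CC)CC)c2ccoc2)CC[C@H](C(C)=C)[C@@]1(C)CO[Si](CC)(CC)CC | intermediate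
12 | methyl (2S,3S,4S,5R,8S)-8-[furan-3-yl(triethylsilyloxy)methyl]-4,8-dimethyl-5-(prop-1-en-2-yl)-4-[(triethylsilyloxy)methyl]-1-oxaspiro[2.5]octane-2-carboxylate (Cα S, C1 S, C2 S, C5 R, C6 S) | COC(=O)[C@H]1O[C@@]12[C@](C)(C(O[Si](CC)(CC)CC)c1ccoc1)CC[C@H](C(C)=C)[C@@]2(C)CO[Si](CC)(CC)CC | intermediate
13 | diol from dihydroxylation of the isopropenyl group of 12 (1,2-dihydroxypropan-2-yl on C5, new carbinol carbon as a mixture; ring centres as in 12, C5 now S) | COC(=O)[C@H]1O[C@@]12[C@](C)(C(O[Si](CC)(CC)CC)c1ccoc1)CC[C@H](C(C)(O)CO)[C@@]2(C)CO[Si](CC)(CC)CC | intermediate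
14 | methyl (2S,3S,4S,5S,8S)-5-acetyl-8-[furan-3-yl(triethylsilyloxy)methyl]-4,8-dimethyl-4-[(triethylsilyloxy)methyl]-1-oxaspiro[2.5]octane-2-carboxylate | COC(=O)[C@H]1O[C@@]12[C@](C)(C(O[Si](CC)(CC)CC)c1ccoc1)CC[C@H](C(C)=O)[C@@]2(C)CO[Si](CC)(CC)CC | intermediate
15 | methyl (2S,3S,4S,5S,8S)-8-[furan-3-yl(triethylsilyloxy)methyl]-5-[(1R)-1-hydroxyethyl]-4,8-dimethyl-4-[(triethylsilyloxy)methyl]-1-oxaspiro[2.5]octane-2-carboxylate | COC(=O)[C@H]1O[C@@]12[C@](C)(C(O[Si](CC)(CC)CC)c1ccoc1)CC[C@H]([C@@H](C)O)[C@@]2(C)CO[Si](CC)(CC)CC | intermediate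
16 | tert-butyldimethylsilyl ether of 15 at the (1R)-carbinol | COC(=O)[C@H]1O[C@@]12[C@](C)(C(O[Si](CC)(CC)CC)c1ccoc1)CC[C@H]([C@@H](C)O[Si](C)(C)C(C)(C)C)[C@@]2(C)CO[Si](CC)(CC)CC | intermediate
17 | methyl (2S,3S,4S,5S,8S)-5-[(1R)-1-(tert-butyldimethylsilyloxy)ethyl]-8-[furan-3-yl(hydroxy)methyl]-4-(hydroxymethyl)-4,8-dimethyl-1-oxaspiro[2.5]octane-2-carboxylate | COC(=O)[C@H]1O[C@@]12[C@](C)(C(O)c1ccoc1)CC[C@H]([C@@H](C)O[Si](C)(C)C(C)(C)C)[C@@]2(C)CO | intermediate
18 | methyl (2S,3S,4R,5S,8R)-5-[(1R)-1-(tert-butyldimethylsilyloxy)ethyl]-4-formyl-8-(furan-3-carbonyl)-4,8-dimethyl-1-oxaspiro[2.5]octane-2-carboxylate | COC(=O)[C@H]1O[C@@]12[C@](C)(C(=O)c1ccoc1)CC[C@H]([C@@H](C)O[Si](C)(C)C(C)(C)C)[C@@]2(C)C=O | intermediate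
19 | 2-methylbut-3-yn-2-ol | C#CC(C)(C)O | starting material
20 | dilithium salt of 19 (acetylide carbon and alkoxide oxygen) | [Li+].[Li+].[C-]#CC(C)(C)[O-] | intermediate
21 | methyl (2S,3S,4S,5S,8R)-5-[(1R)-1-(tert-butyldimethylsilyloxy)ethyl]-4-(1,4-dihydroxy-4-methylpent-2-yn-1-yl)-8-(furan-3-carbonyl)-4,8-dimethyl-1-oxaspiro[2.5]octane-2-carboxylate, C7 carbinol as a mixture | COC(=O)[C@H]1O[C@@]12[C@](C)(C(=O)c1ccoc1)CC[C@H]([C@@H](C)O[Si](C)(C)C(C)(C)C)[C@@]2(C)C(O)C#CC(C)(C)O | intermediate
22 | methyl (2S,3R,4R,5S,8R)-5-[(1R)-1-(tert-butyldimethylsilyloxy)ethyl]-8-(furan-3-carbonyl)-4-(4-hydroxy-4-methylpent-2-ynoyl)-4,8-dimethyl-1-oxaspiro[2.5]octane-2-carboxylate | COC(=O)[C@H]1O[C@@]12[C@](C)(C(=O)c1ccoc1)CC[C@H]([C@@H](C)O[Si](C)(C)C(C)(C)C)[C@@]2(C)C(=O)C#CC(C)(C)O | intermediate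
23 | methyl (2S,3R,4R,5S,8R)-5-[(1R)-1-(tert-butyldimethylsilyloxy)ethyl]-8-(furan-3-carbonyl)-4-[(2Z)-4-hydroxy-3-iodo-4-methylpent-2-enoyl]-4,8-dimethyl-1-oxaspiro[2.5]octane-2-carboxylate (iodine cis to C7) | COC(=O)[C@H]1O[C@@]12[C@](C)(C(=O)c1ccoc1)CC[C@H]([C@@H](C)O[Si](C)(C)C(C)(C)C)[C@@]2(C)C(=O)/C=C(\I)C(C)(C)O | intermediate
24 | methyl propiolate | C#CC(=O)OC | starting material
25 | methyl (Z)-3-(tributylstannyl)acrylate | COC(=O)/C=C\[Sn](CCCC)(CCCC)CCCC | intermediate
26 | Stille product before lactonisation: core of 23 in which iodine is replaced by a (Z)-2-(methoxycarbonyl)vinyl group (C7 cis to C4', C3'=C4' Z, tertiary hydroxyl free; ring centres as in 23) | COC(=O)[C@H]1O[C@@]12[C@](C)(C(=O)c1ccoc1)CC[C@H]([C@@H](C)O[Si](C)(C)C(C)(C)C)[C@@]2(C)C(=O)/C=C(\C=C/C(=O)OC)C(C)(C)O | intermediate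
27 | tert-butyldimethylsilyl ether of the target at the (1R)-carbinol (C7 cis to C4'; exocyclic alkene E by the sequence rule) | COC(=O)[C@H]1O[C@@]12[C@](C)(C(=O)c1ccoc1)CC[C@H]([C@@H](C)O[Si](C)(C)C(C)(C)C)[C@@]2(C)C(=O)/C=C1\C=CC(=O)OC1(C)C | intermediate
28 | methyl (2S,3R,4R,5S,8R)-4-[(2E)-2-(2,2-dimethyl-6-oxo-2H-pyran-3(6H)-ylidene)acetyl]-8-(furan-3-carbonyl)-5-[(1R)-1-hydroxyethyl]-4,8-dimethyl-1-oxaspiro[2.5]octane-2-carboxylate (Cα S, C1 R, C2 R, C5 S, C6 R, carbinol R) | COC(=O)[C@H]1O[C@@]12[C@](C)(C(=O)c1ccoc1)CC[C@H]([C@@H](C)O)[C@@]2(C)C(=O)/C=C1\C=CC(=O)OC1(C)C | target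

Total step count: 16. Longest linear sequence: 15 steps (steps 1 to 13, then 15 and 16); step 14 is a one-step side branch.

Steps most likely to fail

Step 5 (Darzens condensation). Addition of the chloroester enolate to a carbonyl flanked by two quaternary carbons may be too slow, so that self-condensation of the enolate or reversal of the addition before ring closure wins. Attack on the other carbonyl face, or closure with the ester on the C6 side, would also cost material. Fallback, setting out from 10 and coming back at 12: the smaller, more nucleophilic cerium enolate of methyl acetate (LiN(iPr)2, MeOAc, anhydrous CeCl3, THF, −78 °C) would add to the ketone to give the tertiary β-hydroxy ester F1. Its alkoxide–enolate dianion (LiN(iPr)2, 2.2 equiv, −78 °C), which cannot undergo retro-aldol cleavage, would be iodinated at Cα with I2. The resulting lithium alkoxide of the α-iodo-β-hydroxy ester F2 would close in the flask by anti-periplanar displacement of iodide to give 12. The same steric arguments apply to the face of addition and to the side taken by the ester.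

Step 4 (C6 hydroxymethylation). Deprotonation of the hindered C6–H may be slow, the axial C2 methyl may erode facial selectivity, and formaldehyde may be lost by retro-aldol cleavage before silylation. Fallback, setting out from 3 and coming back at 10: the order of the two quaternisations would be reversed. The cross-conjugated enolate of 3 (LiN(iPr)2, THF, −78 °C) would be treated with formaldehyde and Et3SiCl to give the 6,6-disubstituted enone (5R,6S)-2,6-dimethyl-5-(prop-1-en-2-yl)-6-[(triethylsilyloxy)methyl]cyclohex-2-en-1-one F3, where attack anti to isopropenyl is the usual course for a second α′-substitution of carvone. Reductive aldol reaction (LiBH(sBu)3, then 4) would give the aldol (2S,5R,6S)-2-[furan-3-yl(hydroxy)methyl]-2,6-dimethyl-5-(prop-1-en-2-yl)-6-[(triethylsilyloxy)methyl]cyclohexan-1-one F4, and Et3SiOTf with 2,6-lutidine would return to 10. The price is a less predictable face of attack at C2.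

Step 15 (key step). Transmetallation of the internally coordinated (Z)-stannylacrylate may be sluggish, which opens the way to protodestannylation, homocoupling or Z-to-E isomerisation of the iodoenone; the E isomer would let the hydroxyl add to the C7 ketone. Lactonisation of 26 may also stall and need brief warming or a trace of acid. Fallback, setting out from 23 and coming back at 27: the polarity of the coupling would be reversed. Exchange of iodine for tin (Me3SnSnMe3, Pd(PPh3)4, toluene, 60 °C) would give, with retention, the (Z)-β-trimethylstannyl enone F5. Methyl (Z)-3-iodoacrylate F6, made from 24 with NaI in AcOH, is a reactive electrophile of secure geometry. Coupling of F5 with F6 (Pd2(dba)3, AsPh3, CuI, NMP, rt) would form the same C5'–C4' bond and give 26, which lactonises to 27.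

Further compounds

F1 | step 5 | β-hydroxy ester from 10 and methyl acetate, methyl 2-(1-hydroxycyclohexyl)acetate core with ring centres as in 12 | COC(=O)C[C@@]1(O)[C@](C)(C(O[Si](CC)(CC)CC)c2ccoc2)CC[C@H](C(C)=C)[C@@]1(C)CO[Si](CC)(CC)CC
F2 | step 5 | lithium alkoxide of the α-iodo-β-hydroxy ester from F1 (not isolated) | [Li+].COC(=O)[C@H](I)[C@@]1([O-])[C@](C)(C(O[Si](CC)(CC)CC)c2ccoc2)CC[C@H](C(C)=C)[C@@]1(C)CO[Si](CC)(CC)CC
F3 | step 4 | (5R,6S)-2,6-dimethyl-5-(prop-1-en-2-yl)-6-[(triethylsilyloxy)methyl]cyclohex-2-en-1-one | CC1=CC[C@H](C(C)=C)[C@@](C)(CO[Si](CC)(CC)CC)C1=O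
F4 | step 4 | (2S,5R,6S)-2-[furan-3-yl(hydroxy)methyl]-2,6-dimethyl-5-(prop-1-en-2-yl)-6-[(triethylsilyloxy)methyl]cyclohexan-1-one, carbinol carbon as a mixture | O=C1[C@](C)(C(O)c2ccoc2)CC[C@H](C(C)=C)[C@@]1(C)CO[Si](CC)(CC)CC
F5 | step 15 | (Z)-β-trimethylstannyl-γ-hydroxy enone, compound 23 with SnMe3 in place of iodine (tin cis to C7) | COC(=O)[C@H]1O[C@@]12[C@](C)(C(=O)c1ccoc1)CC[C@H]([C@@H](C)O[Si](C)(C)C(C)(C)C)[C@@]2(C)C(=O)/C=C(\[Sn](C)(C)C)C(C)(C)O
F6 | step 15 | methyl (Z)-3-iodoacrylate | COC(=O)/C=C\I
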